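**Plan**
- Numbering is that of the labdane skeleton: ring A = C1–C5 and C10, ring B = C5–C10, C17 = exocyclic CH2, C20 = methyl on C10. The exocyclic C8=C17 methylene of ring B, next to the C9 stereocentre, is what a 6-exo closure of a C8 vinyl radical onto a C9=C11 alkene leaves behind.
- Cuts, in retrosynthetic order: tert-butyl ester; C8–C9 (ring B); C8–Br back to an alkyne; C9=C11 (Julia–Kocienski); the two C–CH3 bonds at C4 and C10; the ring A bonds C10–C1 and C3–C4.
- Forward: a desymmetrised 3-(but-3-enyl)glutarate is annulated to ring A, both quaternary centres are made by methylation, the C5 arm is turned into the alkyne, the side chain is joined, and the bromoalkene closes ring B.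
- Stereochemistry: C5 from the catalytic anhydride opening; C4 and C10 from C5 (methyl anti to the chain); C13 from (R)-3-methylglutaric acid monomethyl ester; C9 in the key step from ring A; the cis ring fusion from the cis arms on C5 and C10.

Key step: step 17

Assumption: (DHQD)2AQN is taken to deliver hemiester 6; if this 3-alkyl anhydride gives the mirror image, the pseudoenantiomer (DHQ)2AQN is used and nothing else changes.

**Step 1**
Reactants: 1 pent-4-enal; 2 dimethyl malonate (2.2 equiv)
Product: 3 tetramethyl 2-(but-3-en-1-yl)propane-1,1,3,3-tetracarboxylate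
Conditions: piperidine (cat.), AcOH (cat.), toluene, rt → 60 °C
Reagents that add atoms: none
Why: Knoevenagel condensation followed by Michael addition of a second malonate, the classical way from an aldehyde to a 3-substituted glutaric acid.

**Step 2**
Reactants: 3
Product: 4 3-(but-3-en-1-yl)pentanedioic acid
Conditions: NaOH, MeOH/H2O, reflux; HCl to pH 1; then neat, 160 °C
Reagents that add atoms: sodium hydroxide, [Na+].[OH-]
Why: Ester saponification followed by thermal decarboxylation of the two malonic acid units; the terminal alkene is inert.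

**Step 3**
Reactants: 4
Product: 5 4-(but-3-en-1-yl)oxane-2,6-dione
Conditions: Ac2O, 100 °C; volatiles removed
Reagents that add atoms: none
Why: Cyclodehydration of a 3-substituted glutaric acid to its six-membered anhydride with acetic anhydride.

**Step 4**
Reactants: 5
Product: 6 (3S)-3-(2-methoxy-2-oxoethyl)hept-6-enoic acid
Conditions: MeOH (10 equiv), (DHQD)2AQN (10 mol %), Et2O, −40 °C
Reagents that add atoms: methanol, CO
Why: Cinchona-alkaloid-catalysed enantioselective methanolysis (desymmetrisation) of a prochiral 3-alkylglutaric anhydride: the catalyst steers methanol to one of the two enantiotopic carbonyl groups, which fixes C5.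

**Step 5**
Reactants: 6
Product: 7 1-tert-butyl 5-methyl (3R)-3-(but-3-en-1-yl)pentanedioate
Conditions: tert-butyl 2,2,2-trichloroacetimidate (2 equiv), CH2Cl2/cyclohexane, rt
Reagents that add atoms: tert-butyl 2,2,2-trichloroacetimidate, CC(C)(C)OC(=N)C(Cl)(Cl)Cl
Why: O-alkylation of the acid by the imidate (tert-butyl cation transfer), which never activates the carboxyl group and so cannot scramble the two ends through the anhydride.

**Step 6**
Reactants: 7; 8 1-chloro-3-iodopropane
Product: 10 1-tert-butyl 3-methyl (2R)-2-(but-3-en-1-yl)cyclohexane-1,3-dicarboxylate (C1/C3 epimer mixture), via chloropropyl diester 9 (not isolated)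
Conditions: LiN(iPr)2 (1.05 equiv), THF, −78 °C, then 8, −78 → −20 °C; LiN(iPr)2 (1.2 equiv), DMPU, −78 °C → rt
Reagents that add atoms: none
Why: Two ester-enolate alkylations in one flask (α,α'-annulation): the iodide end reacts first and the second enolate closes ring A by 6-exo-tet displacement of chloride; either α-carbon may react first because both regioisomers of 9 close to the same ring, and the configurations at C4 and C10 do not matter since both are enolised again in step 7.

**Step 7**
Reactants: 10
Product: 11 1-tert-butyl 3-methyl (1S,2R,3R)-2-(but-3-en-1-yl)-1,3-dimethylcyclohexane-1,3-dicarboxylate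
Conditions: LiN(iPr)2 (2.6 equiv), THF/DMPU, −78 → −30 °C; MeI (5 equiv), −78 → 0 °C
Reagents that add atoms: iodomethane, CI
Why: Exhaustive ester-enolate methylation, as in the Kemp triester synthesis: each methyl should enter on the ring face opposite to the C5 chain, the second one also opposite to the axial ester of the centre already made, so both methyls end cis to each other and trans to the chain (C4 and C10 set from C5).

**Step 8**
Reactants: 11
Product: 12 1-tert-butyl 3-methyl (1S,2R,3R)-1,3-dimethyl-2-(3-oxopropyl)cyclohexane-1,3-dicarboxylate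
Conditions: O3, CH2Cl2, −78 °C; PPh3, −78 °C → rt
Reagents that add atoms: ozone, [O-][O+]=O
Why: Ozonolysis of the terminal alkene with reductive work-up; no other alkene is present at this stage.

**Step 9**
Reactants: 12
Product: 13 1-tert-butyl 3-methyl (1S,2R,3R)-2-(but-3-yn-1-yl)-1,3-dimethylcyclohexane-1,3-dicarboxylate
Conditions: dimethyl (1-diazo-2-oxopropyl)phosphonate, K2CO3, MeOH, 0 °C → rt
Reagents that add atoms: dimethyl (1-diazo-2-oxopropyl)phosphonate, COP(=O)(OC)C(=[N+]=[N-])C(C)=O
Why: Ohira–Bestmann (Seyferth–Gilbert) homologation of the aldehyde to the terminal alkyne (C8≡C17) under mild carbonate conditions that the hindered esters tolerate.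

**Step 10**
Reactants: 13
Product: 14 tert-butyl (1S,2R,3R)-2-(but-3-yn-1-yl)-3-(hydroxymethyl)-1,3-dimethylcyclohexane-1-carboxylate
Conditions: iBu2AlH (2.5 equiv), CH2Cl2, −78 → −20 °C; Rochelle salt work-up
Reagents that add atoms: none
Why: Hydride reduction of an ester: iBu2AlH should reduce the methyl ester while the tert-butyl ester on its quaternary carbon is spared at low temperature; the alcohol is oxidised at once so that it cannot close onto the neighbouring ester.

**Step 11**
Reactants: 14
Product: 15 tert-butyl (1S,2R,3R)-2-(but-3-yn-1-yl)-3-formyl-1,3-dimethylcyclohexane-1-carboxylate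
Conditions: Dess–Martin periodinane, CH2Cl2, 0 °C → rt
Reagents that add atoms: none
Why: Dess–Martin oxidation of a primary neopentyl alcohol to an aldehyde (C9) that has no α-hydrogen and so cannot enolise or epimerise.

**Step 12**
Reactants: 16 (3R)-5-methoxy-3-methyl-5-oxopentanoic acid
Product: 17 methyl (3R)-5-hydroxy-3-methylpentanoate
Conditions: BH3·SMe2, THF, 0 °C → rt; MeOH quench; used directly
Reagents that add atoms: none
Why: Borane reduces the carboxylic acid much faster than the ester (chemoselective acid reduction); the stereocentre (C13) is not involved.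

**Step 13**
Reactants: 17
Product: 18 methyl (3S)-3-methyl-5-[(1-phenyl-1H-tetrazol-5-yl)sulfanyl]pentanoate
Conditions: 1-phenyl-1H-tetrazole-5-thiol, PPh3, DIAD, THF, 0 °C → rt
Reagents that add atoms: 1-phenyl-1H-tetrazole-5-thiol, Sc1nnnn1-c1ccccc1
Why: Mitsunobu thioetherification of the primary alcohol with the acidic tetrazole thiol (the descriptor changes by priority only).

**Step 14**
Reactants: 18
Product: 19 methyl (3S)-3-methyl-5-[(1-phenyl-1H-tetrazol-5-yl)sulfonyl]pentanoate
Conditions: H2O2 (30 %), (NH4)6Mo7O24·4H2O (cat.), EtOH, 0 °C → rt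
Reagents that add atoms: hydrogen peroxide, OO
Why: Molybdate-catalysed hydrogen peroxide oxidation of the sulfide to the sulfone.

**Step 15**
Reactants: 15; 19
Product: 20 tert-butyl (1S,2R,3S)-2-(but-3-yn-1-yl)-3-[(1E,4R)-6-methoxy-4-methyl-6-oxohex-1-en-1-yl]-1,3-dimethylcyclohexane-1-carboxylate
Conditions: KN(SiMe3)2 (1.2 equiv) added to 15 and 19 (1.3 equiv), DME, −60 °C → rt
Reagents that add atoms: none
Why: Julia–Kocienski olefination in Barbier mode, so that the metalated sulfone is trapped by the non-enolisable aldehyde before it can attack its own ester; a phenyltetrazolyl sulfone with an α-branched aldehyde should give the E alkene (C9=C11).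

**Step 16**
Reactants: 20
Product: 22 tert-butyl (1S,2R,3S)-2-(3-bromobut-3-en-1-yl)-3-[(1E,4R)-6-methoxy-4-methyl-6-oxohex-1-en-1-yl]-1,3-dimethylcyclohexane-1-carboxylate, via alkenylborane 21 (not isolated)
Conditions: B-bromo-9-BBN (1.3 equiv), CH2Cl2, 0 °C; then AcOH, 0 °C → rt
Reagents that add atoms: B-bromo-9-borabicyclo[3.3.1]nonane, BrB1C2CCCC1CCC2
Why: Haloboration: the bromoborane adds cis across the terminal alkyne only (boron to C17, bromine to C8) and acetic acid protonolysis of the C–B bond leaves the 2-bromo-1-alkene; the internal alkene and the esters should not react at 0 °C.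

**Step 17**
Reactants: 22
Product: 23 tert-butyl ester of the target, (4S,5R,9R,10S,13R) in labdane numbering
Conditions: Bu3SnH (1.3 equiv), AIBN (0.15 equiv), PhH, 80 °C, syringe-pump addition, final 0.01 M
Reagents that add atoms: none
Why: Bu3Sn• abstracts bromine from C8 to give the sp2 C8 radical, which adds to C9 of the E alkene, and the secondary C11 radical is then reduced by Bu3SnH; the closest known reaction type is the Stork vinyl-radical cyclisation of 2-bromo-1,6- and 1,7-dienes to methylenecycloalkanes. Ring B closes in the 6-exo-trig mode, and the exocyclic C8=C17 bond is the radical's own double bond. C9 is the only new stereocentre: ring A has its alkenyl and ester groups axial and both methyls equatorial, so in the chair-like transition state C4 is axial on the forming ring at C5; a pseudo-axial C11 would clash 1,3-diaxially with C4, hence C11 goes equatorial, which is cis to C20. The cis ring fusion is already fixed by the cis arms on C5 and C10. The step needs 6-exo closure to beat 7-endo closure and direct reduction of the vinyl radical; the stereoelectronic preference for exo attack, the substituent on C11, the lack of any hydrogen on C4 and C10 for 1,5-transfer and a low stationary Bu3SnH concentration should secure this.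

**Step 18**
Reactants: 23
Product: 25 target acid CNP0260608.1, via trimethylsilyl ester 24 (not isolated)
Conditions: Me3SiOTf (3 equiv), 2,6-lutidine (4 equiv), CH2Cl2, 0 °C → rt; aqueous NH4Cl work-up
Reagents that add atoms: none
Why: Silyl-triflate-mediated cleavage of a tert-butyl ester (loss of isobutene to the silyl ester, hydrolysed on work-up), chosen because the lutidine-buffered medium should spare the acid-sensitive exocyclic alkene and the methyl ester.

**Compound list**
1 | pent-4-enal | C=CCCC=O | starting material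
2 | dimethyl malonate | COC(=O)CC(=O)OC | starting material
3 | tetramethyl 2-(but-3-en-1-yl)propane-1,1,3,3-tetracarboxylate | C=CCCC(C(C(=O)OC)C(=O)OC)C(C(=O)OC)C(=O)OC | intermediate
4 | 3-(but-3-en-1-yl)pentanedioic acid | C=CCCC(CC(=O)O)CC(=O)O | intermediate
5 | 4-(but-3-en-1-yl)oxane-2,6-dione | C=CCCC1CC(=O)OC(=O)C1 | intermediate
6 | (3S)-3-(2-methoxy-2-oxoethyl)hept-6-enoic acid | C=CCC[C@@H](CC(=O)O)CC(=O)OC | intermediate
7 | 1-tert-butyl 5-methyl (3R)-3-(but-3-en-1-yl)pentanedioate | C=CCC[C@@H](CC(=O)OC(C)(C)C)CC(=O)OC | intermediate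
8 | 1-chloro-3-iodopropane | ClCCCI | starting material
9 | 1-tert-butyl 5-methyl 3-(but-3-en-1-yl)-4-(3-chloropropyl)pentanedioate, drawn as the isomer alkylated next to the methyl ester (the other regioisomer closes to the same ring; not isolated) | C=CCC[C@@H](CC(=O)OC(C)(C)C)C(CCCCl)C(=O)OC | intermediate
10 | 1-tert-butyl 3-methyl (2R)-2-(but-3-en-1-yl)cyclohexane-1,3-dicarboxylate, C1/C3 epimer mixture | C=CCC[C@@H]1C(C(=O)OC)CCCC1C(=O)OC(C)(C)C | intermediate
11 | 1-tert-butyl 3-methyl (1S,2R,3R)-2-(but-3-en-1-yl)-1,3-dimethylcyclohexane-1,3-dicarboxylate | C=CCC[C@@H]1[C@@](C)(CCC[C@]1(C)C(=O)OC(C)(C)C)C(=O)OC | intermediate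
12 | 1-tert-butyl 3-methyl (1S,2R,3R)-1,3-dimethyl-2-(3-oxopropyl)cyclohexane-1,3-dicarboxylate | O=CCC[C@@H]1[C@@](C)(CCC[C@]1(C)C(=O)OC(C)(C)C)C(=O)OC | intermediate
13 | 1-tert-butyl 3-methyl (1S,2R,3R)-2-(but-3-yn-1-yl)-1,3-dimethylcyclohexane-1,3-dicarboxylate | C#CCC[C@@H]1[C@@](C)(CCC[C@]1(C)C(=O)OC(C)(C)C)C(=O)OC | intermediate
14 | tert-butyl (1S,2R,3R)-2-(but-3-yn-1-yl)-3-(hydroxymethyl)-1,3-dimethylcyclohexane-1-carboxylate | C#CCC[C@@H]1[C@@](C)(CCC[C@]1(C)C(=O)OC(C)(C)C)CO | intermediate
15 | tert-butyl (1S,2R,3R)-2-(but-3-yn-1-yl)-3-formyl-1,3-dimethylcyclohexane-1-carboxylate | C#CCC[C@@H]1[C@@](C)(CCC[C@]1(C)C(=O)OC(C)(C)C)C=O | intermediate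
16 | (3R)-5-methoxy-3-methyl-5-oxopentanoic acid, (R)-3-methylglutaric acid monomethyl ester | OC(=O)C[C@@H](C)CC(=O)OC | starting material
17 | methyl (3R)-5-hydroxy-3-methylpentanoate | OCC[C@@H](C)CC(=O)OC | intermediate
18 | methyl (3S)-3-methyl-5-[(1-phenyl-1H-tetrazol-5-yl)sulfanyl]pentanoate | c1ccccc1-n1nnnc1SCC[C@@H](C)CC(=O)OC | intermediate
19 | methyl (3S)-3-methyl-5-[(1-phenyl-1H-tetrazol-5-yl)sulfonyl]pentanoate | c1ccccc1-n1nnnc1S(=O)(=O)CC[C@@H](C)CC(=O)OC | intermediate
20 | tert-butyl (1S,2R,3S)-2-(but-3-yn-1-yl)-3-[(1E,4R)-6-methoxy-4-methyl-6-oxohex-1-en-1-yl]-1,3-dimethylcyclohexane-1-carboxylate | C#CCC[C@@H]1[C@@](C)(CCC[C@]1(C)C(=O)OC(C)(C)C)/C=C/C[C@@H](C)CC(=O)OC | intermediate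
21 | (Z)-2-bromoalk-1-enyl-9-BBN adduct of 20, boron on C17 and bromine on C8 (not isolated) | Br\C(CC[C@@H]1[C@@](C)(CCC[C@]1(C)C(=O)OC(C)(C)C)/C=C/C[C@@H](C)CC(=O)OC)=C/B1C2CCCC1CCC2 | intermediate
22 | tert-butyl (1S,2R,3S)-2-(3-bromobut-3-en-1-yl)-3-[(1E,4R)-6-methoxy-4-methyl-6-oxohex-1-en-1-yl]-1,3-dimethylcyclohexane-1-carboxylate | C=C(Br)CC[C@@H]1[C@@](C)(CCC[C@]1(C)C(=O)OC(C)(C)C)/C=C/C[C@@H](C)CC(=O)OC | intermediate
23 | tert-butyl ester of the target, (4S,5R,9R,10S,13R), cis-fused | C=C1CC[C@@H]2[C@@](C)(CCC[C@]2(C)C(=O)OC(C)(C)C)[C@@H]1CC[C@@H](C)CC(=O)OC | intermediate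
24 | trimethylsilyl ester of the target (not isolated) | C=C1CC[C@@H]2[C@@](C)(CCC[C@]2(C)C(=O)O[Si](C)(C)C)[C@@H]1CC[C@@H](C)CC(=O)OC | intermediate
25 | CNP0260608.1, (4S,5R,9R,10S,13R) cis-fused labd-8(17)-ene with the C4 carboxylic acid and the C15 methyl ester | C=C1CC[C@@H]2[C@@](C)(CCC[C@]2(C)C(=O)O)[C@@H]1CC[C@@H](C)CC(=O)OC | target

**Count**
Total steps: 18. Longest linear sequence: 15 (steps 1–11 and 15–18).

**Steps most likely to fail**

Step 17. The vinyl radical may take hydrogen from the stannane before it closes, or close or rearrange to the seven-membered ring. The fallback sets out from enyne 20 and uses no radical: palladium-catalysed reductive cyclisation (Pd2(dba)3·CHCl3, P(o-tol)3, AcOH, Et3SiH, toluene). Hydropalladation of the alkyne puts palladium on C8, 6-exo carbopalladation forms C8–C9, and the silane replaces palladium on C11 by hydrogen. This comes back to the route at 23 and makes no new compound.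

Step 7. Facial control may be lost in the second methylation, where the enolate must react through the conformer that suffers allylic strain with the C5 chain. The fallback sets out from 10 and swaps the methyl ester for a nitrile, whose slim, linear metalated form lets the C5 chain stay equatorial, so the methyl can enter opposite to the axial ester of the neighbouring centre. LiOH would give the acid F1; isobutyl chloroformate, N-methylmorpholine and then NH3 the primary amide F2; (CF3CO)2O and pyridine the nitrile F3. Double methylation (LiN(iPr)2, MeI) would give the dimethyl nitrile F4, ozonolysis the aldehyde F5 and Ohira–Bestmann homologation the alkyne nitrile F6. iBu2AlH reduction of the nitrile and hydrolysis of the imine would then give aldehyde 15 directly.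

Step 15. The metalated sulfone may cyclise onto its own ester while addition to the hindered aldehyde is slow. The fallback sets out from 15 and 16 and builds the alkene by cross-coupling. Takai olefination of 15 (CrCl2, CHI3, THF) would give the E vinyl iodide F7. Iododecarboxylation of 16 (PhI(OAc)2, I2, light) would give methyl (3S)-4-iodo-3-methylbutanoate F8, and zinc dust in THF/DMA the alkylzinc iodide F9. Negishi coupling of F9 with F7 (Pd(PPh3)4 cat.) would come back to the route at 20.

**Further compounds**
F1 | step 7 | (2R)-3-(tert-butoxycarbonyl)-2-(but-3-en-1-yl)cyclohexane-1-carboxylic acid, epimer mixture | C=CCC[C@@H]1C(C(=O)O)CCCC1C(=O)OC(C)(C)C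
F2 | step 7 | tert-butyl (2R)-2-(but-3-en-1-yl)-3-carbamoylcyclohexane-1-carboxylate, epimer mixture | C=CCC[C@@H]1C(C(N)=O)CCCC1C(=O)OC(C)(C)C
F3 | step 7 | tert-butyl (2R)-2-(but-3-en-1-yl)-3-cyanocyclohexane-1-carboxylate, epimer mixture | C=CCC[C@@H]1C(C#N)CCCC1C(=O)OC(C)(C)C
F4 | step 7 | tert-butyl 2-(but-3-en-1-yl)-3-cyano-1,3-dimethylcyclohexane-1-carboxylate, methyls cis to each other and trans to the chain | C=CCC[C@@H]1[C@@](C)(CCC[C@]1(C)C(=O)OC(C)(C)C)C#N
F5 | step 7 | tert-butyl 3-cyano-1,3-dimethyl-2-(3-oxopropyl)cyclohexane-1-carboxylate, same configuration | O=CCC[C@@H]1[C@@](C)(CCC[C@]1(C)C(=O)OC(C)(C)C)C#N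
F6 | step 7 | tert-butyl 2-(but-3-yn-1-yl)-3-cyano-1,3-dimethylcyclohexane-1-carboxylate, same configuration | C#CCC[C@@H]1[C@@](C)(CCC[C@]1(C)C(=O)OC(C)(C)C)C#N
F7 | step 15 | tert-butyl 2-(but-3-yn-1-yl)-3-[(E)-2-iodoethenyl]-1,3-dimethylcyclohexane-1-carboxylate, ring configuration as in 15 | C#CCC[C@@H]1[C@@](C)(CCC[C@]1(C)C(=O)OC(C)(C)C)/C=C/I
F8 | step 15 | methyl (3S)-4-iodo-3-methylbutanoate | IC[C@@H](C)CC(=O)OC
F9 | step 15 | [(2S)-4-methoxy-2-methyl-4-oxobutyl]zinc iodide | I[Zn]C[C@@H](C)CC(=O)OC
F0 | step 17 | none | none
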